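**Plan**

1. Retrosynthesis: the chalcone arm is cut first (enone C=C by aldol condensation, then the aryl–acetyl bond). The oxane is then cut across O1–C6 and C4–C5, after C2=C3 is adjusted to an enol ether and C6 to a methyl ketal (retro oxa-Diels–Alder). Last, C3=C4 of the resulting aryl enone is cut (aldol condensation).
2. Enabling feature (oxane: O1, C2 aryl, C3, C4 aryl, C5, C6 arylethyl): O1–C2–C3–C4 is a latent 1-oxadiene, an aryl enone whose C4 carries the 2,4,6-trioxygenated ring that stabilises positive charge there. C5–C6 is a latent 2-methoxyalkene, and C6 bears only H beside its chain, so the ketal oxygen left by the cycloaddition can be replaced by hydride.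
3. Forward: heterodiene (ortho-lithiation/formylation, aldol condensation) and dienophile (ester methylenation) are joined in one cycloaddition that closes the only non-aromatic ring. Ketal reduction and enol-ether hydrogenation give the all-cis oxane; ortho-lithiation/acetylation, a second aldol condensation and removal of five MOM groups complete the chalcone.
4. Stereochemistry: C4 from the chiral Sc(OTf)3–N,N'-dioxide catalyst (face selection on the enone); C6 from axial hydride delivery to the ring oxocarbenium ion; C2 from hydrogenation on the face opposite the two cis substituents; both enones E by thermodynamic control.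

Key step: step 7

Assumption: the sense of face selection of the Sc(OTf)3–N,N'-dioxide complex on the heterodiene is not secured; the enantiomer of the pipecolic-acid-derived ligand is chosen by a trial run so that (4R)-11 is formed.

**Route**

Step 1
Reactants: 1 5-methoxybenzene-1,3-diol (5-methoxyresorcinol)
Product: 2 1-methoxy-3,5-bis(methoxymethoxy)benzene
Conditions: MOMCl (2.5 equiv), i-Pr2NEt (3 equiv), CH2Cl2, 0 °C → rt
Reagents that add atoms: chloromethyl methyl ether (MOMCl), COCCl
Why: Williamson-type O-alkylation of both phenols by the α-chloro ether should be clean under amine base because the phenolic oxygens are far more nucleophilic than the ring carbons; no stereocentre is formed.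

Step 2
Reactants: 2 1-methoxy-3,5-bis(methoxymethoxy)benzene
Product: 4 4-methoxy-2,6-bis(methoxymethoxy)benzaldehyde, via aryllithium 3 (not isolated)
Conditions: n-BuLi (1.1 equiv), THF, 0 °C; DMF, 0 °C → rt; H2O
Reagents that add atoms: N,N-dimethylformamide (DMF), CN(C)C=O; n-butyllithium, [Li]CCCC (lithium of 3 only)
Why: directed ortho-metalation followed by formylation should occur at the carbon flanked by the two OMOM groups, the strongest cooperative pair of directing groups on the ring, and the lithium hemiaminal collapses to the aldehyde only on aqueous work-up, so no over-addition occurs; no stereocentre is formed.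

Step 3
Reactants: 5 1-(4-hydroxyphenyl)ethan-1-one (4'-hydroxyacetophenone)
Product: 6 1-[4-(methoxymethoxy)phenyl]ethan-1-one
Conditions: MOMCl (1.3 equiv), i-Pr2NEt (1.5 equiv), CH2Cl2, 0 °C → rt
Reagents that add atoms: chloromethyl methyl ether (MOMCl), COCCl
Why: Williamson-type O-alkylation of the phenol; the ketone is not enolised by the amine base; no stereocentre is formed.

Step 4
Reactants: 4 4-methoxy-2,6-bis(methoxymethoxy)benzaldehyde; 6 1-[4-(methoxymethoxy)phenyl]ethan-1-one
Product: 7 (2E)-3-[4-methoxy-2,6-bis(methoxymethoxy)phenyl]-1-[4-(methoxymethoxy)phenyl]prop-2-en-1-one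
Conditions: KOH (3 equiv), EtOH, rt
Reagents that add atoms: none
Why: Claisen–Schmidt (crossed aldol) condensation of an enolisable methyl ketone with a non-enolisable aldehyde, the E1cB dehydration giving the conjugated E-enone under thermodynamic control; MOM ethers are stable to hydroxide.

Step 5
Reactants: 8 methyl 3-(4-hydroxyphenyl)propanoate
Product: 9 methyl 3-[4-(methoxymethoxy)phenyl]propanoate
Conditions: MOMCl (1.3 equiv), i-Pr2NEt (1.5 equiv), CH2Cl2, 0 °C → rt
Reagents that add atoms: chloromethyl methyl ether (MOMCl), COCCl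
Why: Williamson-type O-alkylation of the phenol under conditions that leave the methyl ester untouched; no stereocentre is formed.

Step 6
Reactants: 9 methyl 3-[4-(methoxymethoxy)phenyl]propanoate
Product: 10 1-(3-methoxybut-3-en-1-yl)-4-(methoxymethoxy)benzene
Conditions: Cp2TiMe2 (2.2 equiv), toluene, 65 °C, dark; filtration through basic alumina
Reagents that add atoms: dimethyltitanocene (Cp2TiMe2, tetravalent titanium), [CH3-].[CH3-].[Ti+4].[cH-]1cccc1.[cH-]1cccc1 (delivers the CH2 carbon)
Why: Petasis methylenation, in which thermally generated Cp2Ti=CH2 converts the ester carbonyl through an oxatitanacyclobutane into the 1,1-disubstituted enol ether with the double bond fixed at the terminus, under non-acidic conditions that spare the MOM ether and the acid-labile product.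

Step 7
Reactants: 7 (2E)-3-[4-methoxy-2,6-bis(methoxymethoxy)phenyl]-1-[4-(methoxymethoxy)phenyl]prop-2-en-1-one; 10 1-(3-methoxybut-3-en-1-yl)-4-(methoxymethoxy)benzene
Product: 11 (2R,4R)-2-methoxy-4-[4-methoxy-2,6-bis(methoxymethoxy)phenyl]-6-[4-(methoxymethoxy)phenyl]-2-{2-[4-(methoxymethoxy)phenyl]ethyl}-3,4-dihydro-2H-pyran
Conditions: Sc(OTf)3 (10 mol%), C2-symmetric N,N'-dioxide ligand from pipecolic acid with 2,6-diisopropylanilide arms and a propane-1,3-diyl bridge (11 mol%, one enantiomer, of the sense that gives (4R)-11), 10 (3 equiv), 4 Å MS, CH2Cl2, −20 °C → rt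
Reagents that add atoms: none
Why: Proposed new method: a catalytic enantioselective inverse-electron-demand oxa-Diels–Alder reaction of a non-chelating aryl enone, in which the trivalent scandium centre held in the tetradentate N,N'-dioxide binds the carbonyl oxygen of s-cis 7 and the CH2 terminus of 10 attacks C4 in a strongly asynchronous [4π+2π] transition state whose oxocarbenium-like carbon is captured by the metal-bound enolate oxygen, so that the C–C and the O–C bond arise in one event. The closest known reaction types are the face-selective additions to simple chalcones under the same Sc(OTf)3–N,N'-dioxide catalysis (one-point carbonyl binding) and the Eu(fod)3- or Cu(OTf)2–bis(oxazoline)-catalysed hetero-Diels–Alder reactions of enones with enol ethers. The dihydropyran (the future oxane) closes as a [4+2] cycloaddition, in the stepwise limit a six-membered ring closure by O-attack of the enolate on the oxocarbenium carbon. C4 (R) is set by the catalyst, whose anilide arm is taken to cover the Si face so that 10 adds to the Re face; the ketal carbon follows the endo rule (methoxy cis to the aryl) and is planarised again in step 8, so its configuration is of no consequence. Regioselectivity (CH2 to C4, ketal carbon to oxygen) is secured by the matched polarity of the partners, the 2,4,6-trioxygenated ring stabilising positive charge at C4 of the bound enone and the methoxy group stabilising it at the inner carbon of 10. Periselectivity over cyclobutane or open-chain Michael products is secured by the non-transferable methyl group on the enol ether oxygen and by the stability of the six-membered ketal, while sieves and low temperature keep 10 from hydrolysis.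

Step 8
Reactants: 11 (2R,4R)-2-methoxy-4-[4-methoxy-2,6-bis(methoxymethoxy)phenyl]-6-[4-(methoxymethoxy)phenyl]-2-{2-[4-(methoxymethoxy)phenyl]ethyl}-3,4-dihydro-2H-pyran
Product: 12 (2S,4R)-4-[4-methoxy-2,6-bis(methoxymethoxy)phenyl]-6-[4-(methoxymethoxy)phenyl]-2-{2-[4-(methoxymethoxy)phenyl]ethyl}-3,4-dihydro-2H-pyran
Conditions: Et3SiH (5 equiv), TMSOTf (0.2 equiv), CH2Cl2, −78 °C; Et3N quench
Reagents that add atoms: none
Why: ionic hydrogenation of a ketal, in which the silyl triflate ionises the exocyclic C–OMe bond (the more basic oxygen) and Et3SiH delivers hydride axially, antiperiplanar to the ring-oxygen lone pair, to the cyclic oxocarbenium ion in the half-chair that keeps the C4 aryl pseudo-equatorial, so the arylethyl chain ends equatorial and cis to the aryl (2S), while catalytic acid at −78 °C should spare the aryl MOM ethers and the enol ether.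

Step 9
Reactants: 12 (2S,4R)-4-[4-methoxy-2,6-bis(methoxymethoxy)phenyl]-6-[4-(methoxymethoxy)phenyl]-2-{2-[4-(methoxymethoxy)phenyl]ethyl}-3,4-dihydro-2H-pyran
Product: 13 (2S,4R,6S)-4-[4-methoxy-2,6-bis(methoxymethoxy)phenyl]-2-[4-(methoxymethoxy)phenyl]-6-{2-[4-(methoxymethoxy)phenyl]ethyl}oxane
Conditions: H2 (1 atm), Pd/C (5% palladium on carbon), Et3N (0.1 equiv), EtOAc, rt
Reagents that add atoms: none
Why: heterogeneous syn-hydrogenation of the trisubstituted aryl enol ether from the face opposite the two cis, pseudo-equatorial ring substituents (the face that carries only the axial hydrogens at C4 and C6) sets C2 (S) and gives the all-cis, all-equatorial oxane, while the amine additive suppresses hydrogenolysis of the new benzylic C–O bond.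

Step 10
Reactants: 13 (2S,4R,6S)-4-[4-methoxy-2,6-bis(methoxymethoxy)phenyl]-2-[4-(methoxymethoxy)phenyl]-6-{2-[4-(methoxymethoxy)phenyl]ethyl}oxane
Product: 15 1-{6-methoxy-2,4-bis(methoxymethoxy)-3-[(2S,4R,6S)-2-[4-(methoxymethoxy)phenyl]-6-{2-[4-(methoxymethoxy)phenyl]ethyl}oxan-4-yl]phenyl}ethan-1-one, via aryllithium 14 (not isolated)
Conditions: n-BuLi (1.2 equiv), THF, −20 → 0 °C; MeC(O)N(OMe)Me (1.5 equiv), −78 → 0 °C; H2O
Reagents that add atoms: N-methoxy-N-methylacetamide, CC(=O)N(C)OC; n-butyllithium, [Li]CCCC (lithium of 14 only)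
Why: directed ortho-metalation at the ring position flanked by two oxygen donors (OMOM and OMe) of the trioxygenated ring, kinetically far more acidic than the positions next to a single OMOM group on the other two rings, followed by the Weinreb ketone synthesis, whose chelated tetrahedral intermediate prevents over-addition; no stereocentre is formed and the three oxane centres are not touched.

Step 11
Reactants: 15 1-{6-methoxy-2,4-bis(methoxymethoxy)-3-[(2S,4R,6S)-2-[4-(methoxymethoxy)phenyl]-6-{2-[4-(methoxymethoxy)phenyl]ethyl}oxan-4-yl]phenyl}ethan-1-one; 16 4-(methoxymethoxy)benzaldehyde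
Product: 17 (2E)-1-{6-methoxy-2,4-bis(methoxymethoxy)-3-[(2S,4R,6S)-2-[4-(methoxymethoxy)phenyl]-6-{2-[4-(methoxymethoxy)phenyl]ethyl}oxan-4-yl]phenyl}-3-[4-(methoxymethoxy)phenyl]prop-2-en-1-one
Conditions: 16 (1.5 equiv), KOH (5 equiv), EtOH, rt
Reagents that add atoms: none
Why: Claisen–Schmidt condensation of the methyl ketone enolate with a non-enolisable aldehyde, E1cB dehydration giving the E-enone; with all phenols masked no quinone methide can form under base, so the benzylic ether centre C2 is not at risk.

Step 12
Reactants: 17 (2E)-1-{6-methoxy-2,4-bis(methoxymethoxy)-3-[(2S,4R,6S)-2-[4-(methoxymethoxy)phenyl]-6-{2-[4-(methoxymethoxy)phenyl]ethyl}oxan-4-yl]phenyl}-3-[4-(methoxymethoxy)phenyl]prop-2-en-1-one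
Product: 18 (2E)-1-{2,4-dihydroxy-3-[(2S,4R,6S)-2-(4-hydroxyphenyl)-6-[2-(4-hydroxyphenyl)ethyl]oxan-4-yl]-6-methoxyphenyl}-3-(4-hydroxyphenyl)prop-2-en-1-one (CNP0215517.1)
Conditions: 3 M aq HCl, MeOH, rt
Reagents that add atoms: none
Why: acid-catalysed acetal cleavage (methoxymethyl oxocarbenium ions trapped by methanol) frees the five phenols under conditions mild enough to leave the E-enone and the methyl ether untouched, and the all-cis oxane is the thermodynamic isomer, so reversible opening of the benzylic ether cannot erode C2.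

**Compound list**

1 | 5-methoxybenzene-1,3-diol | COc1cc(O)cc(O)c1 | starting material
2 | 1-methoxy-3,5-bis(methoxymethoxy)benzene | COCOc1cc(OC)cc(OCOC)c1 | intermediate
3 | [4-methoxy-2,6-bis(methoxymethoxy)phenyl]lithium | [Li]c1c(OCOC)cc(OC)cc1OCOC | intermediate (not isolated)
4 | 4-methoxy-2,6-bis(methoxymethoxy)benzaldehyde | O=Cc1c(OCOC)cc(OC)cc1OCOC | intermediate
5 | 1-(4-hydroxyphenyl)ethan-1-one | CC(=O)c1ccc(O)cc1 | starting material
6 | 1-[4-(methoxymethoxy)phenyl]ethan-1-one | CC(=O)c1ccc(OCOC)cc1 | intermediate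
7 | (2E)-3-[4-methoxy-2,6-bis(methoxymethoxy)phenyl]-1-[4-(methoxymethoxy)phenyl]prop-2-en-1-one | COCOc1ccc(cc1)C(=O)/C=C/c1c(OCOC)cc(OC)cc1OCOC | intermediate
8 | methyl 3-(4-hydroxyphenyl)propanoate | COC(=O)CCc1ccc(O)cc1 | starting material
9 | methyl 3-[4-(methoxymethoxy)phenyl]propanoate | COC(=O)CCc1ccc(OCOC)cc1 | intermediate
10 | 1-(3-methoxybut-3-en-1-yl)-4-(methoxymethoxy)benzene | C=C(OC)CCc1ccc(OCOC)cc1 | intermediate
11 | (2R,4R)-2-methoxy-4-[4-methoxy-2,6-bis(methoxymethoxy)phenyl]-6-[4-(methoxymethoxy)phenyl]-2-{2-[4-(methoxymethoxy)phenyl]ethyl}-3,4-dihydro-2H-pyran | COCOc1cc(OC)cc(OCOC)c1[C@@H]1C[C@@](OC)(CCc2ccc(OCOC)cc2)OC(c2ccc(OCOC)cc2)=C1 | intermediate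
12 | (2S,4R)-4-[4-methoxy-2,6-bis(methoxymethoxy)phenyl]-6-[4-(methoxymethoxy)phenyl]-2-{2-[4-(methoxymethoxy)phenyl]ethyl}-3,4-dihydro-2H-pyran | COCOc1cc(OC)cc(OCOC)c1[C@@H]1C[C@H](CCc2ccc(OCOC)cc2)OC(c2ccc(OCOC)cc2)=C1 | intermediate
13 | (2S,4R,6S)-4-[4-methoxy-2,6-bis(methoxymethoxy)phenyl]-2-[4-(methoxymethoxy)phenyl]-6-{2-[4-(methoxymethoxy)phenyl]ethyl}oxane | COCOc1cc(OC)cc(OCOC)c1[C@@H]1C[C@H](CCc2ccc(OCOC)cc2)O[C@H](c2ccc(OCOC)cc2)C1 | intermediate
14 | {6-methoxy-2,4-bis(methoxymethoxy)-3-[(2S,4R,6S)-2-[4-(methoxymethoxy)phenyl]-6-{2-[4-(methoxymethoxy)phenyl]ethyl}oxan-4-yl]phenyl}lithium | COc1cc(OCOC)c([C@@H]2C[C@H](CCc3ccc(OCOC)cc3)O[C@H](c3ccc(OCOC)cc3)C2)c(OCOC)c1[Li] | intermediate (not isolated)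
15 | 1-{6-methoxy-2,4-bis(methoxymethoxy)-3-[(2S,4R,6S)-2-[4-(methoxymethoxy)phenyl]-6-{2-[4-(methoxymethoxy)phenyl]ethyl}oxan-4-yl]phenyl}ethan-1-one | COc1cc(OCOC)c([C@@H]2C[C@H](CCc3ccc(OCOC)cc3)O[C@H](c3ccc(OCOC)cc3)C2)c(OCOC)c1C(C)=O | intermediate
16 | 4-(methoxymethoxy)benzaldehyde | COCOc1ccc(C=O)cc1 | starting material
17 | (2E)-1-{6-methoxy-2,4-bis(methoxymethoxy)-3-[(2S,4R,6S)-2-[4-(methoxymethoxy)phenyl]-6-{2-[4-(methoxymethoxy)phenyl]ethyl}oxan-4-yl]phenyl}-3-[4-(methoxymethoxy)phenyl]prop-2-en-1-one | COc1cc(OCOC)c([C@@H]2C[C@H](CCc3ccc(OCOC)cc3)O[C@H](c3ccc(OCOC)cc3)C2)c(OCOC)c1C(=O)/C=C/c1ccc(OCOC)cc1 | intermediate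
18 | (2E)-1-{2,4-dihydroxy-3-[(2S,4R,6S)-2-(4-hydroxyphenyl)-6-[2-(4-hydroxyphenyl)ethyl]oxan-4-yl]-6-methoxyphenyl}-3-(4-hydroxyphenyl)prop-2-en-1-one | COc1cc(O)c([C@@H]2C[C@H](CCc3ccc(O)cc3)O[C@H](c3ccc(O)cc3)C2)c(O)c1C(=O)/C=C/c1ccc(O)cc1 | target

**Step count and risks**

Total steps: 12. Longest linear sequence: 9 steps (1, 2, 4, 7, 8, 9, 10, 11, 12).

Steps most likely to fail:

Step 7 (Proposed new method). What may go wrong: insufficient activation of the electron-rich, doubly ortho-substituted enone by a catalyst that binds through one point only; poor discrimination between the two faces of C4; acid-promoted oligomerisation or hydrolysis of the enol ether; diversion to open-chain Michael or ene products. Fallback with known chemistry, setting out from 7 and returning at 13: an N-heterocyclic-carbene-catalysed formal [4+2] annulation of 7 with the acetyl azolium enolate generated from 4-nitrophenyl acetate (aminoindanol-derived N-mesityl triazolium salt, DBU, THF), a reaction class established for chalcones, should give the enol lactone (4R)-4-[4-methoxy-2,6-bis(methoxymethoxy)phenyl]-6-[4-(methoxymethoxy)phenyl]-3,4-dihydro-2H-pyran-2-one F1 with C4 set by the carbene. Addition of 2-[4-(methoxymethoxy)phenyl]ethylmagnesium bromide at −78 °C opens the lactone, the released aryl enolate keeping the aryl ketone masked until work-up, to the diketone (3R)-3-[4-methoxy-2,6-bis(methoxymethoxy)phenyl]-1,7-bis[4-(methoxymethoxy)phenyl]heptane-1,5-dione F2. Reductive etherification of this 1,5-diketone (Et3SiH, TMSOTf, CH2Cl2, −78 → −20 °C), which passes twice through cyclic oxocarbenium ions with axial hydride delivery, should give the all-cis oxane 13.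

Step 8. What may go wrong: cleavage of the ring C–O bond instead of the exocyclic C–OMe bond at the ketal; proton loss from the cation to a 4H-pyran followed by intermolecular hydride transfer, which would erode the C4 configuration; loss of aryl MOM ethers to the silyl triflate. Fallback, setting out from 11 and returning at 13: loss of methanol under weak acid (PPTS, toluene, 80 °C, 4 Å MS) should give (4R)-4-[4-methoxy-2,6-bis(methoxymethoxy)phenyl]-2-[4-(methoxymethoxy)phenyl]-6-{2-[4-(methoxymethoxy)phenyl]ethyl}-4H-pyran F3, with no carbenium ions accumulating. Hydrogenation of both enol-ether double bonds (H2, Pd/C, EtOAc, Et3N) on the face opposite the C4 aryl should then set C2 and C6 together and give 13 without any Lewis acid.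

Step 12. What may go wrong: acid-mediated isomerisation of the 2'-hydroxychalcone to the flavanone by intramolecular oxa-Michael addition, and solvolytic opening of the 4-hydroxybenzylic ring ether while five acetals are being cleaved. Fallback, setting out from 15 and returning at 18: the four MOM groups are removed at the ketone stage (3 M aq HCl, MeOH, rt), where no enone is present, to give 1-{2,4-dihydroxy-3-[(2S,4R,6S)-2-(4-hydroxyphenyl)-6-[2-(4-hydroxyphenyl)ethyl]oxan-4-yl]-6-methoxyphenyl}ethan-1-one F4. A Claisen–Schmidt condensation of this free polyphenol with unprotected 4-hydroxybenzaldehyde (excess KOH, EtOH/H2O, rt) should then give 18 directly, so that the enone never meets acid.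

**Further compounds**

F1 | step 7 | (4R)-4-[4-methoxy-2,6-bis(methoxymethoxy)phenyl]-6-[4-(methoxymethoxy)phenyl]-3,4-dihydro-2H-pyran-2-one | COCOc1cc(OC)cc(OCOC)c1[C@@H]1CC(=O)OC(c2ccc(OCOC)cc2)=C1
F2 | step 7 | (3R)-3-[4-methoxy-2,6-bis(methoxymethoxy)phenyl]-1,7-bis[4-(methoxymethoxy)phenyl]heptane-1,5-dione | COCOc1cc(OC)cc(OCOC)c1[C@@H](CC(=O)c1ccc(OCOC)cc1)CC(=O)CCc1ccc(OCOC)cc1
F3 | step 8 | (4R)-4-[4-methoxy-2,6-bis(methoxymethoxy)phenyl]-2-[4-(methoxymethoxy)phenyl]-6-{2-[4-(methoxymethoxy)phenyl]ethyl}-4H-pyran | COCOc1cc(OC)cc(OCOC)c1[C@@H]1C=C(CCc2ccc(OCOC)cc2)OC(c2ccc(OCOC)cc2)=C1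
F4 | step 12 | 1-{2,4-dihydroxy-3-[(2S,4R,6S)-2-(4-hydroxyphenyl)-6-[2-(4-hydroxyphenyl)ethyl]oxan-4-yl]-6-methoxyphenyl}ethan-1-one | COc1cc(O)c([C@@H]2C[C@H](CCc3ccc(O)cc3)O[C@H](c3ccc(O)cc3)C2)c(O)c1C(C)=O
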